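**Retrosynthetic overview**

- Rings A (3,4,5-trimethoxyphenyl) and B (the benzo ring) are bought. Only ring C (the 1,4-dioxane) is made, by joining the benzylic oxygen O7 on C7 (the carbon bearing ring A) to the ring B carbon ortho to O8, the ether oxygen that links ring B to C8 (the carbon bearing C9H2OH).
- Enabling feature: ring B carries oxygen on three adjacent carbons with O8 in the middle. A 2,6-dibromo-4-formylphenyl ether is therefore locally symmetric: its two C–Br bonds are equivalent, one becomes the ring C–O bond and the other the free phenol, in one palladium domino with no regiochemical choice and no phenol protection.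
- The acyclic precursor, a (1S,2S)-2-aryloxy-1-arylpropanol, comes from an α-aryloxy β-keto ester by asymmetric transfer hydrogenation with dynamic kinetic resolution (both stereocentres in one step), then ester reduction and tritylation of O9.
- The β-keto ester comes from a crossed Claisen reaction of the aryloxyacetate (from 3,5-dibromo-4-hydroxybenzaldehyde) with 3,4,5-trimethoxybenzoyl chloride. After the key step, acid unmasks the aldehyde and O9, and a Wittig two-carbon homologation gives the E enal.

Key step: step 7

Remark: the sense of induction in step 4 is assumed to follow that of aryl alkyl ketones with Noyori-type catalysts (the (R,R)-TsDPEN complex delivers hydride as in the formation of (R)-1-phenylethanol, which here reads 3S because C8 outranks ring A), and the syn preference is assumed to follow that of α-alkoxy β-keto esters.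

**Route**

Step 1
Reactants: 1 3,5-dibromo-4-hydroxybenzaldehyde
Product: 2 methyl 2-(2,6-dibromo-4-formylphenoxy)acetate
Conditions: methyl bromoacetate (1.2 equiv), K2CO3 (1.5 equiv), DMF, 50 °C
Reagents that add atoms: methyl bromoacetate, COC(=O)CBr
Why: Williamson etherification, in which the acidic 2,6-dibromophenol is fully ionised by K2CO3 and the unhindered α-bromo ester should alkylate the phenoxide oxygen cleanly despite the two ortho bromines; no stereocentre is involved.

Step 2
Reactants: 2 methyl 2-(2,6-dibromo-4-formylphenoxy)acetate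
Product: 3 methyl 2-[2,6-dibromo-4-(1,3-dioxolan-2-yl)phenoxy]acetate
Conditions: ethylene glycol (3 equiv), TsOH·H2O (cat.), toluene, reflux, Dean–Stark trap
Reagents that add atoms: ethylene glycol, OCCO
Why: Acid-catalysed acetalisation with azeotropic removal of water masks the aldehyde, which would otherwise be attacked by the enolate in step 3, reduced in step 4 and, as a para acceptor, would open a Smiles rearrangement path for the C7 alkoxide in step 7.

Step 3
Reactants: 3 methyl 2-[2,6-dibromo-4-(1,3-dioxolan-2-yl)phenoxy]acetate, 4 3,4,5-trimethoxybenzoyl chloride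
Product: 6 methyl 2-[2,6-dibromo-4-(1,3-dioxolan-2-yl)phenoxy]-3-oxo-3-(3,4,5-trimethoxyphenyl)propanoate (racemic), via lithium enolate 5 (not isolated)
Conditions: LiN(SiMe3)2 (2.1 equiv), THF, −78 °C; then 4 (1.05 equiv), −78 to −20 °C; aq NH4Cl
Reagents that add atoms: none
Why: Crossed Claisen condensation (C-acylation of a lithium ester enolate by an aroyl chloride), in which the second equivalent of amide base traps the more acidic β-keto ester as its enolate so that acylation should run to completion; the new α-stereocentre forms racemic and stays labile, which step 4 exploits.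

Step 4
Reactants: 6 methyl 2-[2,6-dibromo-4-(1,3-dioxolan-2-yl)phenoxy]-3-oxo-3-(3,4,5-trimethoxyphenyl)propanoate (racemic)
Product: 7 methyl (2R,3S)-2-[2,6-dibromo-4-(1,3-dioxolan-2-yl)phenoxy]-3-hydroxy-3-(3,4,5-trimethoxyphenyl)propanoate
Conditions: RuCl(p-cymene)[(R,R)-TsDPEN] (1 mol %), HCO2H/Et3N (5:2), CH2Cl2, 30 °C
Reagents that add atoms: none
Why: Noyori asymmetric transfer hydrogenation with dynamic kinetic resolution, in which the α-aryloxy β-keto ester racemises through its enol faster than it is reduced and the ruthenium hydride of the (R,R)-ligand reduces one ketone face of the faster-reacting enantiomer, which should set C7 as S by catalyst control and C8 as R through the syn preference known for α-alkoxy β-keto esters.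

Step 5
Reactants: 7 methyl (2R,3S)-2-[2,6-dibromo-4-(1,3-dioxolan-2-yl)phenoxy]-3-hydroxy-3-(3,4,5-trimethoxyphenyl)propanoate
Product: 8 (1S,2S)-2-[2,6-dibromo-4-(1,3-dioxolan-2-yl)phenoxy]-1-(3,4,5-trimethoxyphenyl)propane-1,3-diol
Conditions: LiBH4 (2 equiv), THF, 0 °C to rt
Reagents that add atoms: none
Why: Chemoselective hydride reduction of the alkoxy-activated ester by LiBH4 should give the 1,3-diol and removes the only acidic C–H at C8, so both stereocentres become configurationally fixed (the descriptor at C8 changes from R to S only through the priority rules); aryl bromides and the acetal are inert.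

Step 6
Reactants: 8 (1S,2S)-2-[2,6-dibromo-4-(1,3-dioxolan-2-yl)phenoxy]-1-(3,4,5-trimethoxyphenyl)propane-1,3-diol
Product: 9 (1S,2S)-2-[2,6-dibromo-4-(1,3-dioxolan-2-yl)phenoxy]-1-(3,4,5-trimethoxyphenyl)-3-(trityloxy)propan-1-ol
Conditions: trityl chloride (1.1 equiv), Et3N, DMAP (cat.), CH2Cl2, rt
Reagents that add atoms: trityl chloride, ClC(c1ccccc1)(c1ccccc1)c1ccccc1
Why: Sterically controlled tritylation should take the primary C9 hydroxyl far faster than the secondary benzylic C7 hydroxyl, leaving only O7 for ring closure (a free O9 could close a competing six-membered ring), and a trityl ether does not migrate under the basic conditions of step 7.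

Step 7
Reactants: 9 (1S,2S)-2-[2,6-dibromo-4-(1,3-dioxolan-2-yl)phenoxy]-1-(3,4,5-trimethoxyphenyl)-3-(trityloxy)propan-1-ol
Product: 11 (2S,3S)-7-(1,3-dioxolan-2-yl)-2-(3,4,5-trimethoxyphenyl)-3-(trityloxymethyl)-2,3-dihydro-1,4-benzodioxin-5-ol, via bromobenzodioxane 10 (not isolated)
Conditions: Pd2(dba)3 (2 mol %), tBuXPhos (8 mol %), Cs2CO3, 1,4-dioxane, 80 °C; then KOH, H2O, 100 °C, same pot; NaH2PO4 buffer work-up
Reagents that add atoms: potassium hydroxide, [K+].[OH-]
Why: Zerovalent palladium bearing tBuXPhos inserts into one of the two equivalent C–Br bonds of ring B, Cs2CO3 deprotonates the C7 hydroxyl, and the resulting seven-membered aryl palladium alkoxide undergoes C–O reductive elimination to bromide 10; after aqueous KOH is added, the same catalyst converts the remaining C–Br bond through an aryl palladium hydroxide into the phenol. Both halves are known reaction types with this ligand class: the Buchwald–Hartwig-type intramolecular etherification of 2-(2-bromophenoxy)alkanols to 1,4-benzodioxanes and the palladium-catalysed hydroxylation of aryl bromides with KOH. Ring C is closed by intramolecular C(sp2)–O reductive elimination, formally a 6-exo closure of O7 on the ring B carbon ortho to O8. No stereocentre is formed and no bond to C7 or C8 is broken, so the (7S,8S) syn array of 9 should be carried with retention into the trans-2,3-disubstituted dioxane. The step needs site selectivity on ring B, which is moot because either bromide of the locally symmetric 2,6-dibromoaryl ether gives the same product while the other is the latent phenol; it needs O7 and not O9 as nucleophile, secured by the trityl ether; and it needs etherification before hydroxylation, secured by withholding hydroxide until 9 is consumed. Reductive elimination must outrun β-hydride elimination of the benzylic alkoxide, which the bulky di-tert-butyl biaryl phosphine favours, and the acetal (no para acceptor on ring B) closes the Smiles rearrangement path and limits alkoxide-induced loss of the aryloxide.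

Step 8
Reactants: 11 (2S,3S)-7-(1,3-dioxolan-2-yl)-2-(3,4,5-trimethoxyphenyl)-3-(trityloxymethyl)-2,3-dihydro-1,4-benzodioxin-5-ol
Product: 12 (2S,3S)-8-hydroxy-2-(hydroxymethyl)-3-(3,4,5-trimethoxyphenyl)-2,3-dihydro-1,4-benzodioxine-6-carbaldehyde
Conditions: HCl (1 M aq), THF, 40 °C
Reagents that add atoms: water, O
Why: Acid hydrolysis should convert the dioxolane to the aldehyde and ionise the trityl ether to the stabilised trityl cation, while the alkyl aryl ether bonds of ring C should survive with both stereocentres intact because a C7 cation is only weakly stabilised by the out-of-plane 4-methoxy group of ring A.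

Step 9
Reactants: 12 (2S,3S)-8-hydroxy-2-(hydroxymethyl)-3-(3,4,5-trimethoxyphenyl)-2,3-dihydro-1,4-benzodioxine-6-carbaldehyde
Product: 13 (2E)-3-[(2S,3S)-8-hydroxy-2-(hydroxymethyl)-3-(3,4,5-trimethoxyphenyl)-2,3-dihydro-1,4-benzodioxin-6-yl]prop-2-enal
Conditions: Ph3P=CHCHO (1.3 equiv), toluene/THF, 70 °C
Reagents that add atoms: (triphenylphosphoranylidene)acetaldehyde, O=CC=P(c1ccccc1)(c1ccccc1)c1ccccc1
Why: Wittig olefination with the formyl-stabilised ylide should give the E enal, and the ylide is too weakly basic to deprotonate the phenol or the alcohol, so no protection is needed.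

**Compound list**

1 | 3,5-dibromo-4-hydroxybenzaldehyde | O=Cc1cc(Br)c(O)c(Br)c1 | starting material
2 | methyl 2-(2,6-dibromo-4-formylphenoxy)acetate | COC(=O)COc1c(Br)cc(C=O)cc1Br | intermediate
3 | methyl 2-[2,6-dibromo-4-(1,3-dioxolan-2-yl)phenoxy]acetate | COC(=O)COc1c(Br)cc(C2OCCO2)cc1Br | intermediate
4 | 3,4,5-trimethoxybenzoyl chloride | COc1cc(C(=O)Cl)cc(OC)c1OC | starting material
5 | lithium enolate of 3 | [Li+].COC([O-])=COc1c(Br)cc(C2OCCO2)cc1Br | intermediate
6 | methyl 2-[2,6-dibromo-4-(1,3-dioxolan-2-yl)phenoxy]-3-oxo-3-(3,4,5-trimethoxyphenyl)propanoate (racemic) | COC(=O)C(Oc1c(Br)cc(C2OCCO2)cc1Br)C(=O)c1cc(OC)c(OC)c(OC)c1 | intermediate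
7 | methyl (2R,3S)-2-[2,6-dibromo-4-(1,3-dioxolan-2-yl)phenoxy]-3-hydroxy-3-(3,4,5-trimethoxyphenyl)propanoate | COC(=O)[C@H](Oc1c(Br)cc(C2OCCO2)cc1Br)[C@@H](O)c1cc(OC)c(OC)c(OC)c1 | intermediate
8 | (1S,2S)-2-[2,6-dibromo-4-(1,3-dioxolan-2-yl)phenoxy]-1-(3,4,5-trimethoxyphenyl)propane-1,3-diol | OC[C@H](Oc1c(Br)cc(C2OCCO2)cc1Br)[C@@H](O)c1cc(OC)c(OC)c(OC)c1 | intermediate
9 | (1S,2S)-2-[2,6-dibromo-4-(1,3-dioxolan-2-yl)phenoxy]-1-(3,4,5-trimethoxyphenyl)-3-(trityloxy)propan-1-ol | c1ccccc1C(c1ccccc1)(c1ccccc1)OC[C@H](Oc1c(Br)cc(C2OCCO2)cc1Br)[C@@H](O)c1cc(OC)c(OC)c(OC)c1 | intermediate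
10 | (2S,3S)-5-bromo-7-(1,3-dioxolan-2-yl)-2-(3,4,5-trimethoxyphenyl)-3-(trityloxymethyl)-2,3-dihydro-1,4-benzodioxine | COc1cc([C@@H]2Oc3cc(C4OCCO4)cc(Br)c3O[C@H]2COC(c2ccccc2)(c2ccccc2)c2ccccc2)cc(OC)c1OC | intermediate
11 | (2S,3S)-7-(1,3-dioxolan-2-yl)-2-(3,4,5-trimethoxyphenyl)-3-(trityloxymethyl)-2,3-dihydro-1,4-benzodioxin-5-ol | COc1cc([C@@H]2Oc3cc(C4OCCO4)cc(O)c3O[C@H]2COC(c2ccccc2)(c2ccccc2)c2ccccc2)cc(OC)c1OC | intermediate
12 | (2S,3S)-8-hydroxy-2-(hydroxymethyl)-3-(3,4,5-trimethoxyphenyl)-2,3-dihydro-1,4-benzodioxine-6-carbaldehyde | COc1cc([C@@H]2Oc3cc(C=O)cc(O)c3O[C@H]2CO)cc(OC)c1OC | intermediate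
13 | (2E)-3-[(2S,3S)-8-hydroxy-2-(hydroxymethyl)-3-(3,4,5-trimethoxyphenyl)-2,3-dihydro-1,4-benzodioxin-6-yl]prop-2-enal | COc1cc([C@@H]2Oc3cc(/C=C/C=O)cc(O)c3O[C@H]2CO)cc(OC)c1OC | target

**Step count and risks**

Total step count: 9. Longest linear sequence: 9 steps (1 to 13).

Step 7. What may go wrong: β-hydride elimination at the palladium alkoxide (oxidation of the C7 carbinol coupled to hydrodebromination), alkoxide-induced expulsion of the dibromophenoxide from C8, or hydroxylation of both C–Br bonds before ring closure. The fallback sets out from 9 and comes back at 11, giving up the domino for a stepwise copper and boron sequence. Ullmann etherification of 9 (CuI, 3,4,7,8-tetramethyl-1,10-phenanthroline, Cs2CO3, toluene, 100 °C), which has no β-hydride pathway, should give the bromobenzodioxane 10, now isolated. Miyaura borylation of 10 (bis(pinacolato)diboron, PdCl2(dppf), KOAc, 1,4-dioxane, 90 °C) should give the arylboronic pinacol ester F1. Oxidation of F1 (NaBO3·4H2O, THF/H2O, rt) returns to phenol 11.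

Step 4. What may go wrong: slow racemisation relative to reduction or poor facial discrimination next to the bulky 2,6-dibromoaryloxy group, giving a mixture of diastereomers or low enantiomeric purity, or acetal loss in the formic acid medium followed by aldehyde reduction. The fallback sets out from 3 and comes back at 8, replacing catalyst control by auxiliary control and bypassing steps 3 to 5. Saponification of 3 (LiOH, THF/H2O, 0 °C) should give the aryloxyacetic acid F2. Activation as the pivalic mixed anhydride (pivaloyl chloride, Et3N, THF, −20 °C) and acylation of (R)-4-benzyl-1,3-oxazolidin-2-one in the presence of LiCl should give the N-aryloxyacetyl oxazolidinone F3. An Evans syn aldol reaction with 3,4,5-trimethoxybenzaldehyde (Bu2BOTf, iPr2NEt, CH2Cl2, −78 to 0 °C, H2O2 work-up) should give the (2R,3S) syn aldol adduct F4 through the Z boron enolate and a Zimmerman–Traxler chair. Reductive removal of the auxiliary (LiBH4, THF/MeOH, 0 °C) gives diol 8 directly.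

Step 9. What may go wrong: a second olefination of the product enal (over-homologation to the dienal) or sluggish conversion of the electron-rich aldehyde. The fallback sets out from 12 and comes back at 13, building the enal by olefination to the ester and redox adjustment. Horner–Wadsworth–Emmons olefination of 12 (triethyl phosphonoacetate, LiCl, DBU, MeCN, rt) should give the ethyl E-cinnamate F5. Reduction with excess iBu2AlH (CH2Cl2, −78 °C) should give the allylic alcohol F6. MnO2 (CH2Cl2, rt) should oxidise the allylic alcohol selectively in the presence of the saturated primary alcohol to give 13.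

**Further compounds**

F1 | step 7 | 2-[(2S,3S)-7-(1,3-dioxolan-2-yl)-2-(3,4,5-trimethoxyphenyl)-3-(trityloxymethyl)-2,3-dihydro-1,4-benzodioxin-5-yl]-4,4,5,5-tetramethyl-1,3,2-dioxaborolane | COc1cc([C@@H]2Oc3cc(C4OCCO4)cc(B4OC(C)(C)C(C)(C)O4)c3O[C@H]2COC(c2ccccc2)(c2ccccc2)c2ccccc2)cc(OC)c1OC
F2 | step 4 | 2-[2,6-dibromo-4-(1,3-dioxolan-2-yl)phenoxy]acetic acid | OC(=O)COc1c(Br)cc(C2OCCO2)cc1Br
F3 | step 4 | (4R)-4-benzyl-3-{2-[2,6-dibromo-4-(1,3-dioxolan-2-yl)phenoxy]acetyl}-1,3-oxazolidin-2-one | O=C(COc1c(Br)cc(C2OCCO2)cc1Br)N1C(=O)OC[C@H]1Cc1ccccc1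
F4 | step 4 | (4R)-4-benzyl-3-[(2R,3S)-2-[2,6-dibromo-4-(1,3-dioxolan-2-yl)phenoxy]-3-hydroxy-3-(3,4,5-trimethoxyphenyl)propanoyl]-1,3-oxazolidin-2-one | O=C([C@H](Oc1c(Br)cc(C2OCCO2)cc1Br)[C@@H](O)c1cc(OC)c(OC)c(OC)c1)N1C(=O)OC[C@H]1Cc1ccccc1
F5 | step 9 | ethyl (2E)-3-[(2S,3S)-8-hydroxy-2-(hydroxymethyl)-3-(3,4,5-trimethoxyphenyl)-2,3-dihydro-1,4-benzodioxin-6-yl]prop-2-enoate | COc1cc([C@@H]2Oc3cc(/C=C/C(=O)OCC)cc(O)c3O[C@H]2CO)cc(OC)c1OC
F6 | step 9 | (2S,3S)-3-(hydroxymethyl)-7-[(1E)-3-hydroxyprop-1-en-1-yl]-2-(3,4,5-trimethoxyphenyl)-2,3-dihydro-1,4-benzodioxin-5-ol | COc1cc([C@@H]2Oc3cc(/C=C/CO)cc(O)c3O[C@H]2CO)cc(OC)c1OC
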